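C1 acid ⇐ primary alcohol (late oxidation); the last skeletal bond made is C6–CH2 of the side chain, joining a 6-methoxy-6-methyl-1,2-dioxane (fragment A) to a homoallylic zinc reagent (fragment B) that already carries the E alkene and the epoxycyclohexane.
Enabling feature: C6 of the 1,2-dioxane (ring O1–O2–C3–C4–C5–C6) is a quaternary carbon bound to peroxide oxygen O1, i.e. a masked ketone that can ionise to a cyclic peroxycarbenium ion; C3, 1,4 to it across the six-membered ring, fixes the half-chair and directs axial attack.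
Fragment A: Evans syn aldol sets C2 and C3; ozonolysis in MeOH and a 6-exo SN2 peroxide closure with inversion at C3 build the 1,2-dioxane.
Fragment B: Sharpless epoxidation of β-cyclogeraniol puts the oxirane on the purchased cyclohexene; a vinyl epoxide and a B-alkyl Suzuki coupling with (E)-4-iodopent-3-en-1-ol fix the E alkene.
Ring order: cyclohexane (bought), oxirane (step 9), 1,2-dioxane (step 7); the coupling closes no ring but creates the last stereocentre, C6.

Key step: step 15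

Assumption: the fully substituted, sterically shielded epoxide is taken to survive TMSOTf at −78 °C when a hindered pyridine is present; C3 and C6 denote the dioxane carbons bearing the propanoate side chain and the methyl group.

Step 1
Reactants: 1 ethyl 4-methylpent-4-enoate
Product: 2 4-methylpent-4-enal
Conditions: i-Bu2AlH, CH2Cl2, −78 °C; aq. potassium sodium tartrate
Reagents that add atoms: none
Why: Partial ester reduction stops at the aluminium hemiacetal at −78 °C, which releases the aldehyde only on work-up, and the isolated alkene is inert.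

Step 2
Reactants: 2 4-methylpent-4-enal; 3 (4R)-4-benzyl-3-propanoyl-1,3-oxazolidin-2-one
Product: 5 (4R)-4-benzyl-3-[(2R,3S)-3-hydroxy-2,6-dimethylhept-6-enoyl]-1,3-oxazolidin-2-one, via dibutylboron Z-enolate 4 (not isolated)
Conditions: Bu2BOTf, i-Pr2NEt, CH2Cl2, 0 °C; 2, −78 to 0 °C; pH 7 buffer, MeOH, H2O2
Reagents that add atoms: none
Why: Evans syn aldol reaction, in which the Z boron enolate reacts through a closed chair transition state on the enolate face opposite the benzyl group of the (R)-auxiliary and should set C2 (R) and C3 (S) together.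

Step 3
Reactants: 5 (4R)-4-benzyl-3-[(2R,3S)-3-hydroxy-2,6-dimethylhept-6-enoyl]-1,3-oxazolidin-2-one
Product: 6 (2S,3S)-2,6-dimethylhept-6-ene-1,3-diol
Conditions: LiBH4, MeOH (1 equiv), Et2O, 0 °C
Reagents that add atoms: none
Why: Reductive cleavage of the activated imide carbonyl by borohydride releases the auxiliary and touches no stereocentre.

Step 4
Reactants: 6 (2S,3S)-2,6-dimethylhept-6-ene-1,3-diol
Product: 7 (2S,3S)-1-{[tert-butyl(diphenyl)silyl]oxy}-2,6-dimethylhept-6-en-3-ol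
Conditions: TBDPSCl, imidazole, CH2Cl2, 0 °C
Reagents that add atoms: tert-butyl(chloro)diphenylsilane CC(C)(C)[Si](Cl)(c1ccccc1)c1ccccc1
Why: Sterically controlled silylation should take the primary hydroxyl selectively over the hindered secondary one.

Step 5
Reactants: 7 (2S,3S)-1-{[tert-butyl(diphenyl)silyl]oxy}-2,6-dimethylhept-6-en-3-ol
Product: 8 (2S,3S)-1-{[tert-butyl(diphenyl)silyl]oxy}-2,6-dimethylhept-6-en-3-yl methanesulfonate
Conditions: MsCl, Et3N, CH2Cl2, 0 °C
Reagents that add atoms: methanesulfonyl chloride CS(Cl)(=O)=O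
Why: O-Sulfonylation converts the C3 hydroxyl into a leaving group with retention, preparing the later SN2 inversion.

Step 6
Reactants: 8 (2S,3S)-1-{[tert-butyl(diphenyl)silyl]oxy}-2,6-dimethylhept-6-en-3-yl methanesulfonate
Product: 9 (2S,3S)-1-{[tert-butyl(diphenyl)silyl]oxy}-6-hydroperoxy-6-methoxy-2-methylheptan-3-yl methanesulfonate (both C6 epimers)
Conditions: O3, CH2Cl2/MeOH, −78 °C; N2 purge
Reagents that add atoms: ozone [O-][O+]=O; methanol CO
Why: Criegee ozonolysis of the 1,1-disubstituted alkene gives formaldehyde and the ketone O-oxide, which methanol traps as the α-methoxy hydroperoxide, the C6 centre being erased again in step 15.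

Step 7
Reactants: 9 (2S,3S)-1-{[tert-butyl(diphenyl)silyl]oxy}-6-hydroperoxy-6-methoxy-2-methylheptan-3-yl methanesulfonate
Product: 10 tert-butyl{(2S)-2-[(3R)-6-methoxy-6-methyl-1,2-dioxan-3-yl]propoxy}diphenylsilane (both C6 epimers)
Conditions: KOt-Bu, 18-crown-6, toluene, 0 °C
Reagents that add atoms: none
Why: Intramolecular Williamson-type SN2 alkylation of the hydroperoxide anion (6-exo-tet) closes the 1,2-dioxane with inversion at C3, turning the syn aldol array into the required (3R) C–O–O centre anti to the C-methyl group.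

Step 8
Reactants: 11 β-cyclocitral (2,6,6-trimethylcyclohex-1-ene-1-carbaldehyde)
Product: 12 β-cyclogeraniol ((2,6,6-trimethylcyclohex-1-en-1-yl)methanol)
Conditions: NaBH4, MeOH, 0 °C
Reagents that add atoms: none
Why: 1,2-Reduction of the hindered enal by borohydride gives the allylic alcohol needed as directing group.

Step 9
Reactants: 12 β-cyclogeraniol
Product: 13 [(1R,6R)-2,2,6-trimethyl-7-oxabicyclo[4.1.0]heptan-1-yl]methanol
Conditions: Ti(Oi-Pr)4 (10 mol%), D-(−)-diethyl tartrate (12 mol%), t-BuOOH, 4 Å MS, CH2Cl2, −20 °C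
Reagents that add atoms: tert-butyl hydroperoxide CC(C)(C)OO
Why: Sharpless asymmetric epoxidation, in which the titanium tartrate complex binds the allylic alcohol and delivers oxygen to one enantiotopic face of the tetrasubstituted alkene, D-(−)-tartrate being the enantiomer expected by the usual face rule to give the (1R,6R) epoxide with both centres formed together by syn addition.

Step 10
Reactants: 13 [(1R,6R)-2,2,6-trimethyl-7-oxabicyclo[4.1.0]heptan-1-yl]methanol
Product: 14 (1S,6R)-2,2,6-trimethyl-7-oxabicyclo[4.1.0]heptane-1-carbaldehyde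
Conditions: Pr4N[RuO4] (5 mol%), N-methylmorpholine N-oxide, 4 Å MS, CH2Cl2, rt
Reagents that add atoms: none
Why: Ley–Griffith oxidation under neutral conditions takes the primary alcohol to the aldehyde without touching the acid-labile epoxide, and the quaternary α-carbon cannot epimerise.

Step 11
Reactants: 14 (1S,6R)-2,2,6-trimethyl-7-oxabicyclo[4.1.0]heptane-1-carbaldehyde
Product: 15 (1S,6R)-1-ethenyl-2,2,6-trimethyl-7-oxabicyclo[4.1.0]heptane
Conditions: Ph3PCH3Br, KOt-Bu, THF, 0 °C to rt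
Reagents that add atoms: methyltriphenylphosphonium bromide C[P+](c1ccccc1)(c1ccccc1)c1ccccc1.[Br-]
Why: Wittig methylenation of the non-enolisable aldehyde, the hindered epoxide being inert to the unstabilised ylide.

Step 12
Reactants: 16 pent-3-yn-1-ol
Product: 18 (3E)-4-iodopent-3-en-1-ol, via alkenylzirconocene 17 (not isolated)
Conditions: Cp2Zr(H)Cl (2.2 equiv), THF, rt to 40 °C; I2, 0 °C
Reagents that add atoms: iodine II
Why: Hydrozirconation adds Zr–H syn across the alkyne with zirconium settling on the less hindered methyl-bearing carbon, and iodinolysis with retention should give the E iodide (iodine trans to the hydroxyethyl chain).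

Step 13
Reactants: 15 (1S,6R)-1-ethenyl-2,2,6-trimethyl-7-oxabicyclo[4.1.0]heptane; 18 (3E)-4-iodopent-3-en-1-ol
Product: 20 (3E)-4-methyl-6-[(1S,6R)-2,2,6-trimethyl-7-oxabicyclo[4.1.0]heptan-1-yl]hex-3-en-1-ol, via B-alkyl-9-BBN 19 (not isolated)
Conditions: 9-BBN, THF, rt; then 18, PdCl2(dppf) (5 mol%), AsPh3, Cs2CO3, DMF/H2O, rt
Reagents that add atoms: none
Why: Anti-Markovnikov hydroboration of the terminal alkene followed by B-alkyl Suzuki–Miyaura coupling, which retains the alkenyl iodide geometry and so fixes the E trisubstituted alkene.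

Step 14
Reactants: 20 (3E)-4-methyl-6-[(1S,6R)-2,2,6-trimethyl-7-oxabicyclo[4.1.0]heptan-1-yl]hex-3-en-1-ol
Product: 21 (1S,6R)-1-[(3E)-6-iodo-3-methylhex-3-en-1-yl]-2,2,6-trimethyl-7-oxabicyclo[4.1.0]heptane
Conditions: I2, PPh3, imidazole, CH2Cl2, 0 °C
Reagents that add atoms: iodine II
Why: Appel-type iodination (iodide displaces the alkoxyphosphonium ion) of the primary alcohol under imidazole-buffered conditions.

Step 15
Reactants: 21 (1S,6R)-1-[(3E)-6-iodo-3-methylhex-3-en-1-yl]-2,2,6-trimethyl-7-oxabicyclo[4.1.0]heptane; 10 tert-butyl{(2S)-2-[(3R)-6-methoxy-6-methyl-1,2-dioxan-3-yl]propoxy}diphenylsilane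
Product: 25 tert-butyl{(2S)-2-[(3R,6R)-6-methyl-6-{(3E)-4-methyl-6-[(1S,6R)-2,2,6-trimethyl-7-oxabicyclo[4.1.0]heptan-1-yl]hex-3-en-1-yl}-1,2-dioxan-3-yl]propoxy}diphenylsilane, via dialkylzinc 22 (not isolated), via mixed alkylzinc 23 (not isolated), via peroxycarbenium triflate 24 (not isolated)
Conditions: 21, Et2Zn (neat), CuI (cat.), 50 °C, then vacuum; (Me3SiCH2)2Zn, CH2Cl2, 0 °C; then 10, TMSOTf, 2,6-di-tert-butyl-4-methylpyridine, CH2Cl2, −78 to −40 °C
Reagents that add atoms: none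
Why: Proposed new method: TMSOTf should ionise the ketone-derived peroxyketal 10 (loss of MeOSiMe3) to the cyclic peroxycarbenium ion 24, which the σ-nucleophilic C–Zn bond of the salt-free mixed reagent 23 (Me3SiCH2 as the non-transferable group) should alkylate at carbon faster than it attacks the O–O bond, because dialkyl peroxides are poor electrophiles towards organozincs at −78 °C whereas carbenium ions are excellent ones; the closest known reaction types are the Lewis-acid Hosomi–Sakurai and Mukaiyama substitutions of 3-alkoxy-1,2-dioxanes and -dioxolanes through peroxycarbenium ions and the TMSOTf-mediated alkylation of oxocarbenium ions (from α-acetoxy ethers) by dialkylzincs. No ring is closed, since the 1,2-dioxane and the oxirane are both carried in intact. The only new stereocentre, C6, is controlled by C3: in the half-chair cation the C3 side chain sits pseudo-equatorial and the nucleophile enters along the axial trajectory that leads directly to a chair, which places the new chain cis to the C3 substituent (6R), as in six-membered oxocarbenium ions. The step needs C- over O-alkylation and survival of the tetrasubstituted epoxide and the trisubstituted alkene; the first is secured by cationic activation of C6, the second by the low temperature, the hindered pyridine that removes adventitious TfOH, the absence of halide salts and the shielding of the epoxide by its flanking quaternary carbon, the third by the far higher nucleophilicity of the C–Zn bond.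

Step 16
Reactants: 25 tert-butyl{(2S)-2-[(3R,6R)-6-methyl-6-{(3E)-4-methyl-6-[(1S,6R)-2,2,6-trimethyl-7-oxabicyclo[4.1.0]heptan-1-yl]hex-3-en-1-yl}-1,2-dioxan-3-yl]propoxy}diphenylsilane
Product: 26 (2S)-2-[(3R,6R)-6-methyl-6-{(3E)-4-methyl-6-[(1S,6R)-2,2,6-trimethyl-7-oxabicyclo[4.1.0]heptan-1-yl]hex-3-en-1-yl}-1,2-dioxan-3-yl]propan-1-ol
Conditions: Bu4NF, AcOH, THF, 0 °C to rt
Reagents that add atoms: none
Why: Fluoride-mediated desilylation, with acetic acid buffering to suppress base-induced Kornblum–DeLaMare fragmentation at C3.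

Step 17
Reactants: 26 (2S)-2-[(3R,6R)-6-methyl-6-{(3E)-4-methyl-6-[(1S,6R)-2,2,6-trimethyl-7-oxabicyclo[4.1.0]heptan-1-yl]hex-3-en-1-yl}-1,2-dioxan-3-yl]propan-1-ol
Product: 28 (2R)-2-[(3R,6R)-6-methyl-6-{(3E)-4-methyl-6-[(1S,6R)-2,2,6-trimethyl-7-oxabicyclo[4.1.0]heptan-1-yl]hex-3-en-1-yl}-1,2-dioxan-3-yl]propanoic acid (CNP0252106.4), via aldehyde 27 (not isolated)
Conditions: TEMPO (20 mol%), PhI(OAc)2, MeCN/aq. pH 7 phosphate buffer, rt
Reagents that add atoms: water O
Why: Oxoammonium (TEMPO) oxidation of the primary alcohol through the aldehyde hydrate to the acid under buffered, near-neutral conditions that should leave the dialkyl peroxide, the epoxide, the alkene and the α-stereocentre untouched.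

Compound list
1 | ethyl 4-methylpent-4-enoate | CCOC(=O)CCC(C)=C | starting material
2 | 4-methylpent-4-enal | O=CCCC(C)=C | intermediate
3 | (4R)-4-benzyl-3-propanoyl-1,3-oxazolidin-2-one | CCC(=O)N1[C@H](Cc2ccccc2)COC1=O | starting material
4 | dibutylboron (Z)-enolate of 3 | C/C=C(\OB(CCCC)CCCC)N1[C@H](Cc2ccccc2)COC1=O | intermediate
5 | (4R)-4-benzyl-3-[(2R,3S)-3-hydroxy-2,6-dimethylhept-6-enoyl]-1,3-oxazolidin-2-one | C=C(C)CC[C@@H]([C@@H](C)C(=O)N1[C@H](Cc2ccccc2)COC1=O)O | intermediate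
6 | (2S,3S)-2,6-dimethylhept-6-ene-1,3-diol | C=C(C)CC[C@@H]([C@@H](C)CO)O | intermediate
7 | (2S,3S)-1-{[tert-butyl(diphenyl)silyl]oxy}-2,6-dimethylhept-6-en-3-ol | C=C(C)CC[C@@H]([C@@H](C)CO[Si](c1ccccc1)(c1ccccc1)C(C)(C)C)O | intermediate
8 | (2S,3S)-1-{[tert-butyl(diphenyl)silyl]oxy}-2,6-dimethylhept-6-en-3-yl methanesulfonate | C=C(C)CC[C@@H]([C@@H](C)CO[Si](c1ccccc1)(c1ccccc1)C(C)(C)C)OS(C)(=O)=O | intermediate
9 | (2S,3S)-1-{[tert-butyl(diphenyl)silyl]oxy}-6-hydroperoxy-6-methoxy-2-methylheptan-3-yl methanesulfonate (both C6 epimers) | COC(C)(OO)CC[C@@H]([C@@H](C)CO[Si](c1ccccc1)(c1ccccc1)C(C)(C)C)OS(C)(=O)=O | intermediate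
10 | tert-butyl{(2S)-2-[(3R)-6-methoxy-6-methyl-1,2-dioxan-3-yl]propoxy}diphenylsilane (both C6 epimers) | COC1(C)CC[C@H]([C@@H](C)CO[Si](c2ccccc2)(c2ccccc2)C(C)(C)C)OO1 | intermediate
11 | β-cyclocitral (2,6,6-trimethylcyclohex-1-ene-1-carbaldehyde) | CC1=C(C=O)C(C)(C)CCC1 | starting material
12 | β-cyclogeraniol ((2,6,6-trimethylcyclohex-1-en-1-yl)methanol) | CC1=C(CO)C(C)(C)CCC1 | intermediate
13 | [(1R,6R)-2,2,6-trimethyl-7-oxabicyclo[4.1.0]heptan-1-yl]methanol | OC[C@@]12O[C@]1(C)CCCC2(C)C | intermediate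
14 | (1S,6R)-2,2,6-trimethyl-7-oxabicyclo[4.1.0]heptane-1-carbaldehyde | O=C[C@@]12O[C@]1(C)CCCC2(C)C | intermediate
15 | (1S,6R)-1-ethenyl-2,2,6-trimethyl-7-oxabicyclo[4.1.0]heptane | C=C[C@@]12O[C@]1(C)CCCC2(C)C | intermediate
16 | pent-3-yn-1-ol | CC#CCCO | starting material
17 | chlorozirconocene alkoxide of (3E)-4-(chlorozirconocenyl)pent-3-en-1-ol | C/C(=C\CCO[Zr](Cl)(C1C=CC=C1)C1C=CC=C1)[Zr](Cl)(C1C=CC=C1)C1C=CC=C1 | intermediate
18 | (3E)-4-iodopent-3-en-1-ol | C/C(I)=C\CCO | intermediate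
19 | 9-{2-[(1S,6R)-2,2,6-trimethyl-7-oxabicyclo[4.1.0]heptan-1-yl]ethyl}-9-borabicyclo[3.3.1]nonane | C(CB1C2CCCC1CCC2)[C@@]12O[C@]1(C)CCCC2(C)C | intermediate
20 | (3E)-4-methyl-6-[(1S,6R)-2,2,6-trimethyl-7-oxabicyclo[4.1.0]heptan-1-yl]hex-3-en-1-ol | C/C(=C\CCO)CC[C@@]12O[C@]1(C)CCCC2(C)C | intermediate
21 | (1S,6R)-1-[(3E)-6-iodo-3-methylhex-3-en-1-yl]-2,2,6-trimethyl-7-oxabicyclo[4.1.0]heptane | C/C(=C\CCI)CC[C@@]12O[C@]1(C)CCCC2(C)C | intermediate
22 | bis{(3E)-4-methyl-6-[(1S,6R)-2,2,6-trimethyl-7-oxabicyclo[4.1.0]heptan-1-yl]hex-3-en-1-yl}zinc | C/C(=C\CC[Zn]CC/C=C(\C)CC[C@@]12O[C@]1(C)CCCC2(C)C)CC[C@@]12O[C@]1(C)CCCC2(C)C | intermediate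
23 | {(3E)-4-methyl-6-[(1S,6R)-2,2,6-trimethyl-7-oxabicyclo[4.1.0]heptan-1-yl]hex-3-en-1-yl}[(trimethylsilyl)methyl]zinc | C/C(=C\CC[Zn]C[Si](C)(C)C)CC[C@@]12O[C@]1(C)CCCC2(C)C | intermediate
24 | (3R)-3-[(2S)-1-{[tert-butyl(diphenyl)silyl]oxy}propan-2-yl]-6-methyl-4,5-dihydro-3H-1,2-dioxin-1-ium triflate | CC1=[O+]O[C@@H]([C@@H](C)CO[Si](c2ccccc2)(c2ccccc2)C(C)(C)C)CC1.[O-]S(=O)(=O)C(F)(F)F | intermediate
25 | tert-butyl{(2S)-2-[(3R,6R)-6-methyl-6-{(3E)-4-methyl-6-[(1S,6R)-2,2,6-trimethyl-7-oxabicyclo[4.1.0]heptan-1-yl]hex-3-en-1-yl}-1,2-dioxan-3-yl]propoxy}diphenylsilane | C/C(=C\CC[C@]1(C)CC[C@H]([C@@H](C)CO[Si](c2ccccc2)(c2ccccc2)C(C)(C)C)OO1)CC[C@@]12O[C@]1(C)CCCC2(C)C | intermediate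
26 | (2S)-2-[(3R,6R)-6-methyl-6-{(3E)-4-methyl-6-[(1S,6R)-2,2,6-trimethyl-7-oxabicyclo[4.1.0]heptan-1-yl]hex-3-en-1-yl}-1,2-dioxan-3-yl]propan-1-ol | C/C(=C\CC[C@]1(C)CC[C@H]([C@@H](C)CO)OO1)CC[C@@]12O[C@]1(C)CCCC2(C)C | intermediate
27 | (2R)-2-[(3R,6R)-6-methyl-6-{(3E)-4-methyl-6-[(1S,6R)-2,2,6-trimethyl-7-oxabicyclo[4.1.0]heptan-1-yl]hex-3-en-1-yl}-1,2-dioxan-3-yl]propanal | C/C(=C\CC[C@]1(C)CC[C@H]([C@@H](C)C=O)OO1)CC[C@@]12O[C@]1(C)CCCC2(C)C | intermediate
28 | (2R)-2-[(3R,6R)-6-methyl-6-{(3E)-4-methyl-6-[(1S,6R)-2,2,6-trimethyl-7-oxabicyclo[4.1.0]heptan-1-yl]hex-3-en-1-yl}-1,2-dioxan-3-yl]propanoic acid (CNP0252106.4) | C/C(=C\CC[C@]1(C)CC[C@H]([C@@H](C)C(=O)O)OO1)CC[C@@]12O[C@]1(C)CCCC2(C)C | target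

Total step count: 17. Longest linear sequence: 10 steps (steps 1–7, then 15–17).

Steps most likely to fail

1. Step 15 (the proposed new method). The organozinc may attack the O–O bond or transfer a β-hydride instead of alkylating C6, the Lewis acid may open the epoxide, or reaction through the pseudo-axial conformer may erode facial selectivity. The fallback sets out from 10 (and from borane 19, made from 15 as in step 13) and returns to the route at 25, so that the epoxide only meets palladium and base. A Hosomi–Sakurai reaction of 10 with allyltrimethylsilane and TMSOTf (CH2Cl2, −78 °C), a known reaction of alkoxy-1,2-dioxanes, should give the 6-allyl dioxane F1 with the same axial preference. Hydroboration–oxidation (9-BBN; NaBO3) should give the alcohol F2, Dess–Martin oxidation the aldehyde F3, and Corey–Fuchs dibromo-olefination (CBr4, PPh3) the 1,1-dibromoalkene F4. Trans-selective palladium-catalysed monoalkylation of F4 with borane 19 [PdCl2(dppf), Cs2CO3] should give the (Z)-bromoalkene F5, and Negishi methylation of the remaining bromide with retention [Me2Zn, Pd(Pt-Bu3)2] should give 25.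

2. Step 7. Base-induced elimination of the β-branched secondary mesylate, or fragmentation of the hydroperoxy ketal anion, may outrun the 6-exo displacement. The fallback sets out from 8 and returns at 10; it uses weakly basic aqueous peroxide and closes the ring by hemiketalisation. Ozonolysis of 8 with reductive work-up (O3, CH2Cl2, −78 °C; Me2S) should give the keto mesylate F6. Perhydrolysis of the sulfonate with inversion (50% aq. H2O2, KOH, MeOH/THF, 0 °C) should give the γ-hydroperoxy ketone, which closes spontaneously to the peroxy hemiketal F7. Exchange in methanol (MeOH, pyridinium p-toluenesulfonate) should give 10.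

3. Step 17. Epimerisation or β-elimination of the β-peroxy aldehyde intermediate, or acid-induced opening of the epoxide during the late oxidation, may erode the product. The fallback sets out from 10 and returns at 28; the oxidation is done before the epoxide and alkene are present. Desilylation of 10 (Bu4NF, AcOH) should give the alcohol F8, TEMPO/PhI(OAc)2 oxidation the acid F9, and Me3SiCHN2 the methyl ester F10. The coupling of step 15, run with 23 on F10, should give the ester F11, and mild saponification (LiOH, THF/H2O, 0 °C) should give 28.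

Further compounds
F1 | step 15 | tert-butyl{(2S)-2-[(3R,6S)-6-methyl-6-(prop-2-en-1-yl)-1,2-dioxan-3-yl]propoxy}diphenylsilane | C=CC[C@]1(C)CC[C@H]([C@@H](C)CO[Si](c2ccccc2)(c2ccccc2)C(C)(C)C)OO1
F2 | step 15 | tert-butyl{(2S)-2-[(3R,6R)-6-(3-hydroxypropyl)-6-methyl-1,2-dioxan-3-yl]propoxy}diphenylsilane | OCCC[C@]1(C)CC[C@H]([C@@H](C)CO[Si](c2ccccc2)(c2ccccc2)C(C)(C)C)OO1
F3 | step 15 | tert-butyl{(2S)-2-[(3R,6S)-6-methyl-6-(3-oxopropyl)-1,2-dioxan-3-yl]propoxy}diphenylsilane | O=CCC[C@]1(C)CC[C@H]([C@@H](C)CO[Si](c2ccccc2)(c2ccccc2)C(C)(C)C)OO1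
F4 | step 15 | tert-butyl{(2S)-2-[(3R,6R)-6-(4,4-dibromobut-3-en-1-yl)-6-methyl-1,2-dioxan-3-yl]propoxy}diphenylsilane | BrC(Br)=CCC[C@]1(C)CC[C@H]([C@@H](C)CO[Si](c2ccccc2)(c2ccccc2)C(C)(C)C)OO1
F5 | step 15 | tert-butyl{(2S)-2-[(3R,6R)-6-{(3Z)-4-bromo-6-[(1S,6R)-2,2,6-trimethyl-7-oxabicyclo[4.1.0]heptan-1-yl]hex-3-en-1-yl}-6-methyl-1,2-dioxan-3-yl]propoxy}diphenylsilane | Br/C(=C\CC[C@]1(C)CC[C@H]([C@@H](C)CO[Si](c2ccccc2)(c2ccccc2)C(C)(C)C)OO1)CC[C@@]12O[C@]1(C)CCCC2(C)C
F6 | step 7 | (2S,3S)-1-{[tert-butyl(diphenyl)silyl]oxy}-2-methyl-6-oxoheptan-3-yl methanesulfonate | CC(=O)CC[C@@H]([C@@H](C)CO[Si](c1ccccc1)(c1ccccc1)C(C)(C)C)OS(C)(=O)=O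
F7 | step 7 | (6R)-6-[(2S)-1-{[tert-butyl(diphenyl)silyl]oxy}propan-2-yl]-3-methyl-1,2-dioxan-3-ol (both C3 epimers) | CC1(O)CC[C@H]([C@@H](C)CO[Si](c2ccccc2)(c2ccccc2)C(C)(C)C)OO1
F8 | step 17 | (2S)-2-[(3R)-6-methoxy-6-methyl-1,2-dioxan-3-yl]propan-1-ol | COC1(C)CC[C@H]([C@@H](C)CO)OO1
F9 | step 17 | (2R)-2-[(3R)-6-methoxy-6-methyl-1,2-dioxan-3-yl]propanoic acid | COC1(C)CC[C@H]([C@@H](C)C(=O)O)OO1
F10 | step 17 | methyl (2R)-2-[(3R)-6-methoxy-6-methyl-1,2-dioxan-3-yl]propanoate | COC1(C)CC[C@H]([C@@H](C)C(=O)OC)OO1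
F11 | step 17 | methyl (2R)-2-[(3R,6R)-6-methyl-6-{(3E)-4-methyl-6-[(1S,6R)-2,2,6-trimethyl-7-oxabicyclo[4.1.0]heptan-1-yl]hex-3-en-1-yl}-1,2-dioxan-3-yl]propanoate | C/C(=C\CC[C@]1(C)CC[C@H]([C@@H](C)C(=O)OC)OO1)CC[C@@]12O[C@]1(C)CCCC2(C)C
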